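**Plan**
- Enabling feature: each 3,5-dihydroxyphenyl ring is bound through its C1, meta to both hydroxyls, to C3 of an outer dihydrobenzofuran (DHB1 on ring A beside the stilbene, DHB3 on ring C at the far end; DHB2 on ring B lies between). A chain C(=O)CH2C(=O)CH2C(=O)CH3 on C3 gives exactly this 1,3,5 pattern when its methyl carbon closes onto the first carbonyl.
- Cuts: five O–CH3 bonds; in each resorcinol ring the bond from the carbon on C3 to its ortho carbon (aldol), back to a bis(triketone); the two chains back to C3 methyl esters and pentane-2,4-dione; the ring A–vinyl bond; the C2–C3 bonds of DHB1, DHB2 and DHB3 (rhodium carbene C–H insertion); the ring A O–CH2 bond; the ring C–carbonyl carbon bond.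
- Forward: keto ester phenol 4 (used twice) → DHB3 → boronate added to the ring B aldehyde, ketone, diaryl carbene → DHB2 → ring A unit attached as an ether → DHB1 → stilbene → both resorcinol rings in one step → demethylation.
- Stereochemistry: C2 of DHB3 and DHB1 from catalyst-controlled insertion with Rh2(S-PTTL)4 (PTTL = N-phthaloyl-tert-leucinate), their C3 by base epimerisation to trans; C3 of DHB2 from Rh2(R-PTAD)4 (PTAD = N-phthaloyl-(1-adamantyl)glycinate), its C2 by acid equilibration to trans; the E-alkene comes from the vinylboronate.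

Key step: step 20

Assumption: the sense of induction of the two chiral dirhodium carboxylates is taken as written (S-tert-leucinate catalyst gives 2R in the ester series, R-adamantylglycinate catalyst gives 3R in the diaryl series); if a model insertion shows the opposite sense, the mirror-image catalyst is used and nothing else changes.

**Route**

Step 1
Reactants: 1 1-bromo-3,5-dimethoxybenzene; 2 methyl chlorooxoacetate
Product: 3 methyl 2-(2-bromo-4,6-dimethoxyphenyl)-2-oxoacetate
Conditions: AlCl3, CH2Cl2, −20 → 0 °C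
Reagents that add atoms: none
Why: Friedel–Crafts acylation should take the position ortho to bromine and para to one methoxy group, the site also taken in formylation and acetylation of this arene, and any 4-acyl isomer would be removed by crystallisation.

Step 2
Reactants: 3 methyl 2-(2-bromo-4,6-dimethoxyphenyl)-2-oxoacetate
Product: 4 methyl 2-(2-bromo-6-hydroxy-4-methoxyphenyl)-2-oxoacetate
Conditions: BCl3, CH2Cl2, −78 → 0 °C; then H2O
Reagents that add atoms: none
Why: Chelation-controlled ortho-demethylation, in which BCl3 bound between the ketone oxygen and the neighbouring methoxy group should cleave only that ether and leave the para methoxy group and the ester.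

Step 3
Reactants: 4 methyl 2-(2-bromo-6-hydroxy-4-methoxyphenyl)-2-oxoacetate; 5 4-methoxybenzyl chloride
Product: 6 methyl 2-[2-bromo-4-methoxy-6-(4-methoxybenzyloxy)phenyl]-2-oxoacetate
Conditions: K2CO3, NaI (cat.), DMF, 25 °C
Reagents that add atoms: none
Why: Williamson ether synthesis on an acidic, hydrogen-bonded phenol with a reactive benzylic chloride should be clean, and the methylene installed here becomes C2 of DHB3.

Step 4
Reactants: 6 methyl 2-[2-bromo-4-methoxy-6-(4-methoxybenzyloxy)phenyl]-2-oxoacetate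
Product: 8 methyl 2-[2-bromo-4-methoxy-6-(4-methoxybenzyloxy)phenyl]-2-diazoacetate, via tosylhydrazone 7 (not isolated)
Conditions: TsNHNH2, MeOH, 50 °C; evaporate; then DBU, CH2Cl2, 0 → 25 °C
Reagents that add atoms: p-toluenesulfonyl hydrazide, Cc1ccc(cc1)S(=O)(=O)NN
Why: Condensation at the only ketone followed by Bamford–Stevens loss of sulfinate from the α-keto ester tosylhydrazone should give the aryl diazoacetate without a diazo transfer to a doubly ortho-substituted arylacetate.

Step 5
Reactants: 8 methyl 2-[2-bromo-4-methoxy-6-(4-methoxybenzyloxy)phenyl]-2-diazoacetate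
Product: 10 methyl (2R,3R)-4-bromo-6-methoxy-2-(4-methoxyphenyl)-2,3-dihydrobenzofuran-3-carboxylate (trans ester), via cis ester 9 (not isolated)
Conditions: Rh2(S-PTTL)4 (2 mol %), toluene, −78 → −40 °C; then NaOMe (cat.), MeOH, 40 °C
Reagents that add atoms: none
Why: Intramolecular rhodium carbene 1,5 C–H insertion into the benzylic ether methylene should close the five-membered ring as the cis ester with C2 (2R) set by the chiral catalyst, and methoxide then epimerises C3 through the ester enolate to the more stable trans ester while the bromide stays inert.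

Step 6
Reactants: 10 methyl (2R,3R)-4-bromo-6-methoxy-2-(4-methoxyphenyl)-2,3-dihydrobenzofuran-3-carboxylate
Product: 11 methyl (2R,3R)-6-methoxy-2-(4-methoxyphenyl)-4-(4,4,5,5-tetramethyl-1,3,2-dioxaborolan-2-yl)-2,3-dihydrobenzofuran-3-carboxylate
Conditions: B2pin2, Pd(dppf)Cl2 (5 mol %), KOAc, dioxane, 90 °C
Reagents that add atoms: bis(pinacolato)diboron, CC1(C)OB(OC1(C)C)B1OC(C)(C)C(C)(C)O1
Why: Miyaura borylation turns the bromide into a carbon nucleophile under acetate base, which should be too weak to disturb the trans ester whose acidic C3–H rules out any aryllithium.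

Step 7
Reactants: 12 tert-butyl 4-hydroxybenzoate
Product: 13 tert-butyl 3-formyl-4-hydroxybenzoate
Conditions: MgCl2, Et3N, (CH2O)n, MeCN, reflux
Reagents that add atoms: paraformaldehyde, C=O
Why: Magnesium phenoxide-directed ortho-formylation (Casnati–Skattebøl reaction) should deliver the aldehyde only ortho to the hydroxyl, the para position being blocked by the ester.

Step 8
Reactants: 13 tert-butyl 3-formyl-4-hydroxybenzoate; 5 4-methoxybenzyl chloride
Product: 14 tert-butyl 3-formyl-4-(4-methoxybenzyloxy)benzoate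
Conditions: K2CO3, DMF, 50 °C
Reagents that add atoms: none
Why: Williamson ether synthesis installs the methylene that becomes C2 of DHB2, with its 4-methoxyphenyl group.

Step 9
Reactants: 11 methyl (2R,3R)-6-methoxy-2-(4-methoxyphenyl)-4-(4,4,5,5-tetramethyl-1,3,2-dioxaborolan-2-yl)-2,3-dihydrobenzofuran-3-carboxylate; 14 tert-butyl 3-formyl-4-(4-methoxybenzyloxy)benzoate
Product: 15 methyl (2R,3R)-4-{[5-(tert-butoxycarbonyl)-2-(4-methoxybenzyloxy)phenyl](hydroxy)methyl}-6-methoxy-2-(4-methoxyphenyl)-2,3-dihydrobenzofuran-3-carboxylate (both carbinol epimers)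
Conditions: [Rh(OH)(cod)]2 (3 mol %), K3PO4, dioxane/H2O, 60 °C
Reagents that add atoms: none
Why: Rhodium-catalysed 1,2-addition of an arylboronate to an aldehyde should join ring C to the future C3 of DHB2 under near-neutral aqueous conditions that both esters tolerate, and the uncontrolled carbinol centre is removed in step 10.

Step 10
Reactants: 15 diaryl carbinol (both epimers)
Product: 16 methyl (2R,3R)-4-[5-(tert-butoxycarbonyl)-2-(4-methoxybenzyloxy)benzoyl]-6-methoxy-2-(4-methoxyphenyl)-2,3-dihydrobenzofuran-3-carboxylate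
Conditions: Dess–Martin periodinane, NaHCO3, CH2Cl2, 0 → 25 °C
Reagents that add atoms: none
Why: Dess–Martin oxidation of a doubly benzylic secondary alcohol should give the diaryl ketone under buffered conditions without touching the epimerisable ester.

Step 11
Reactants: 16 diaryl ketone
Product: 17 N-(tert-butyldimethylsilyl)hydrazone of ketone 16
Conditions: TBSNHNHTBS, Sc(OTf)3 (1 mol %), toluene, 80 °C
Reagents that add atoms: 1,2-bis(tert-butyldimethylsilyl)hydrazine, CC(C)(C)[Si](C)(C)NN[Si](C)(C)C(C)(C)C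
Why: Lewis acid-catalysed condensation with the bis-silyl hydrazine should give the N-silyl hydrazone without free hydrazine, which spares the neighbouring methyl ester from hydrazinolysis and from closure to a benzodiazepinone.

Step 12
Reactants: 17 N-silyl hydrazone
Product: 20 tert-butyl (2S,3R)-3-[(2R,3R)-6-methoxy-3-(methoxycarbonyl)-2-(4-methoxyphenyl)-2,3-dihydrobenzofuran-4-yl]-2-(4-methoxyphenyl)-2,3-dihydrobenzofuran-5-carboxylate (DHB2 cis), via free hydrazone 18 (not isolated), via diazo compound 19 (not isolated)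
Conditions: Bu4NF/AcOH (1:1), THF, −20 °C; MnO2, CH2Cl2, 0 °C, filter; Rh2(R-PTAD)4 (1 mol %), CH2Cl2, −20 → 0 °C
Reagents that add atoms: none
Why: Fluoride desilylation, MnO2 oxidation to the diaryldiazomethane and rhodium donor/donor carbene 1,5 C–H insertion into the ArO–CH2–Ar methylene should close DHB2 as the cis ring with C3 (3R) set by the chiral catalyst, every other C–H being reachable only through a bridged ring.

Step 13
Reactants: 20 cis-DHB2 tert-butyl ester
Product: 21 (2R,3R)-3-[(2R,3R)-6-methoxy-3-(methoxycarbonyl)-2-(4-methoxyphenyl)-2,3-dihydrobenzofuran-4-yl]-2-(4-methoxyphenyl)-2,3-dihydrobenzofuran-5-carboxylic acid (DHB2 trans)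
Conditions: TFA/CH2Cl2 (1:3), 0 → 25 °C
Reagents that add atoms: none
Why: Acid cleaves the tert-butyl ester and at the same time equilibrates C2 of DHB2 by reversible ionisation of the benzylic C2–O bond (4-methoxybenzyl cation and phenol, helped by the para carboxyl group), which should reclose to the more stable 2,3-trans ring with C3 untouched.

Step 14
Reactants: 21 carboxylic acid
Product: 22 methyl (2R,3R)-4-[(2R,3R)-5-(hydroxymethyl)-2-(4-methoxyphenyl)-2,3-dihydrobenzofuran-3-yl]-6-methoxy-2-(4-methoxyphenyl)-2,3-dihydrobenzofuran-3-carboxylate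
Conditions: BH3·SMe2, THF, 0 → 25 °C; then H2O
Reagents that add atoms: none
Why: Borane reduction takes a carboxylic acid much faster than an ester, so the ring B acid should become the benzylic alcohol while the C3 methyl ester of DHB3 is kept.

Step 15
Reactants: 22 benzylic alcohol; 4 methyl 2-(2-bromo-6-hydroxy-4-methoxyphenyl)-2-oxoacetate
Product: 23 methyl 2-[2-bromo-4-methoxy-6-({(2R,3R)-3-[(2R,3R)-6-methoxy-3-(methoxycarbonyl)-2-(4-methoxyphenyl)-2,3-dihydrobenzofuran-4-yl]-2-(4-methoxyphenyl)-2,3-dihydrobenzofuran-5-yl}methoxy)phenyl]-2-oxoacetate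
Conditions: PPh3, DIAD, THF, 0 → 25 °C
Reagents that add atoms: none
Why: Mitsunobu etherification of the acidic phenol with the primary benzylic alcohol should form the ring A O–CH2 bond without acid or base that could ionise the 4-alkoxybenzyl position.

Step 16
Reactants: 23 aryl ether keto ester
Product: 25 aryl diazoacetate corresponding to 23 (C=N2 in place of the ketone C=O), via tosylhydrazone 24 (not isolated)
Conditions: TsNHNH2, MeOH/THF, 50 °C; evaporate; then DBU, CH2Cl2, 0 → 25 °C
Reagents that add atoms: p-toluenesulfonyl hydrazide, Cc1ccc(cc1)S(=O)(=O)NN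
Why: As in step 4, condensation at the only ketone and Bamford–Stevens elimination should give the diazo ester, the hindered methyl ester of DHB3 being inert to the sulfonyl hydrazide.

Step 17
Reactants: 25 aryl diazoacetate
Product: 27 methyl (2R,3R)-4-bromo-6-methoxy-2-{(2R,3R)-3-[(2R,3R)-6-methoxy-3-(methoxycarbonyl)-2-(4-methoxyphenyl)-2,3-dihydrobenzofuran-4-yl]-2-(4-methoxyphenyl)-2,3-dihydrobenzofuran-5-yl}-2,3-dihydrobenzofuran-3-carboxylate (all three rings trans), via cis-DHB1 ester 26 (not isolated)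
Conditions: Rh2(S-PTTL)4 (2 mol %), toluene/CH2Cl2, −60 → −30 °C; then NaOMe (cat.), MeOH/THF, 40 °C
Reagents that add atoms: none
Why: The same rhodium carbene 1,5 C–H insertion closes DHB1 with C2 (2R) fixed by the catalyst and not by the remote centres, and methoxide epimerisation at C3 should give the trans ester while the trans ester of DHB3 is already at equilibrium.

Step 18
Reactants: 27 bromo diester; 28 (E)-2-[2-(4-methoxyphenyl)ethenyl]-4,4,5,5-tetramethyl-1,3,2-dioxaborolane
Product: 29 diester stilbene (27 with the (E)-2-(4-methoxyphenyl)ethenyl group in place of bromine)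
Conditions: Pd(OAc)2 (5 mol %), SPhos (10 mol %), K3PO4, toluene/H2O, 80 °C
Reagents that add atoms: none
Why: Suzuki–Miyaura coupling of the hindered aryl bromide with the E-alkenylboronate should proceed with retention of alkene geometry, and it is placed after the last carbene step so that no alkene meets a rhodium carbene.

Step 19
Reactants: 29 diester stilbene; 30 pentane-2,4-dione
Product: 32 bis(triketone) (each C3 of DHB1 and DHB3 bears C(=O)CH2C(=O)CH2C(=O)CH3), via dilithio dianion 31 (not isolated)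
Conditions: 30 (8 equiv), LiN(iPr)2 (16 equiv), THF, −78 → 0 °C; add 29, 0 → 25 °C; then 1 M HCl
Reagents that add atoms: none
Why: Claisen-type acylation of the terminal carbanion of a β-diketone dianion by an ester is the known route to 1,3,5-triketones, excess dianion makes up for the base consumed by the product, and an ester that is deprotonated at C3 instead should return as the trans ester on quench because the endocyclic C2–O bond is poorly aligned for phenoxide loss.

Step 20
Reactants: 32 bis(triketone)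
Product: 34 tetraol pentamethyl ether (each triketone chain converted into a 3,5-dihydroxyphenyl ring on C3), via bis aldol adduct 33 (not isolated)
Conditions: KOH (1 M aq), MeOH/THF, N2, 0 → 25 °C; then 1 M HCl to pH 4
Reagents that add atoms: none
Why: Hydroxide converts each chain into its polyenolate, the terminal methyl carbon (C6' of the chain) adds to the carbonyl carbon bound to C3 (C1'), the tertiary aldolate loses water and the cyclohexenedione tautomerises to the benzene ring, so that C1' becomes the ring carbon on C3 and the C3' and C5' oxygens become the two meta hydroxyls. The closest known reaction is the base-mediated aldol cyclisation and aromatisation of 2,4,6-triketones to 5-substituted resorcinols (polyketide-type aromatisation). Each ring closes in the 6-(enolexo)-exo-trig mode and no stereocentre is created, since C1' ends as an sp2 carbon. The step needs C-aldol closure in preference to O-cyclisation to a 4-pyranone, which the basic medium secures because pyranone formation needs acid, and among the aldol modes only C6' to C1' can aromatise, the attack of C3 on the C5' carbonyl giving a spiro aldol that reverts. The C3 centres should survive because in base the C1' carbonyl sits in a delocalised enolate, the endocyclic C2–O bond lies orthogonal to a C3 carbanion so that phenoxide loss (the reverse of a 5-endo-trig closure) is slow, and reprotonation returns the more stable 2,3-trans ring. The five methyl ethers and the E-stilbene are inert to aqueous KOH at room temperature.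

Step 21
Reactants: 34 tetraol pentamethyl ether
Product: 35 CNP0184803.1 (target)
Conditions: BBr3 (excess), CH2Cl2, −78 → 0 °C; then H2O
Reagents that add atoms: none
Why: Lewis acid ether cleavage with BBr3 removes the five aryl methyl ethers, and since all three rings are already 2,3-trans any reversible C2–O ionisation should return the same configuration.

**Compound list**
1 | 1-bromo-3,5-dimethoxybenzene | COc1cc(Br)cc(OC)c1 | starting material
2 | methyl chlorooxoacetate | COC(=O)C(Cl)=O | starting material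
3 | methyl 2-(2-bromo-4,6-dimethoxyphenyl)-2-oxoacetate | COC(=O)C(=O)c1c(Br)cc(OC)cc1OC | intermediate
4 | methyl 2-(2-bromo-6-hydroxy-4-methoxyphenyl)-2-oxoacetate | COC(=O)C(=O)c1c(Br)cc(OC)cc1O | intermediate
5 | 4-methoxybenzyl chloride | COc1ccc(CCl)cc1 | starting material
6 | methyl 2-[2-bromo-4-methoxy-6-(4-methoxybenzyloxy)phenyl]-2-oxoacetate | COC(=O)C(=O)c1c(Br)cc(OC)cc1OCc1ccc(OC)cc1 | intermediate
7 | N-tosylhydrazone of 6 | COC(=O)C(=NNS(=O)(=O)c1ccc(C)cc1)c1c(Br)cc(OC)cc1OCc1ccc(OC)cc1 | intermediate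
8 | methyl 2-[2-bromo-4-methoxy-6-(4-methoxybenzyloxy)phenyl]-2-diazoacetate | COC(=O)C(=[N+]=[N-])c1c(Br)cc(OC)cc1OCc1ccc(OC)cc1 | intermediate
9 | methyl (2R,3S)-4-bromo-6-methoxy-2-(4-methoxyphenyl)-2,3-dihydrobenzofuran-3-carboxylate (cis) | Brc1cc(OC)cc2c1[C@H](C(=O)OC)[C@H](c1ccc(OC)cc1)O2 | intermediate
10 | methyl (2R,3R)-4-bromo-6-methoxy-2-(4-methoxyphenyl)-2,3-dihydrobenzofuran-3-carboxylate (trans) | Brc1cc(OC)cc2c1[C@@H](C(=O)OC)[C@H](c1ccc(OC)cc1)O2 | intermediate
11 | methyl (2R,3R)-6-methoxy-2-(4-methoxyphenyl)-4-(4,4,5,5-tetramethyl-1,3,2-dioxaborolan-2-yl)-2,3-dihydrobenzofuran-3-carboxylate | CC1(C)OB(OC1(C)C)c1cc(OC)cc2c1[C@@H](C(=O)OC)[C@H](c1ccc(OC)cc1)O2 | intermediate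
12 | tert-butyl 4-hydroxybenzoate | CC(C)(C)OC(=O)c1ccc(O)cc1 | starting material
13 | tert-butyl 3-formyl-4-hydroxybenzoate | CC(C)(C)OC(=O)c1ccc(O)c(C=O)c1 | intermediate
14 | tert-butyl 3-formyl-4-(4-methoxybenzyloxy)benzoate | CC(C)(C)OC(=O)c1ccc(OCc2ccc(OC)cc2)c(C=O)c1 | intermediate
15 | diaryl carbinol from 11 and 14 (DHB3 2R,3R; carbinol centre as both epimers) | CC(C)(C)OC(=O)c1ccc(OCc2ccc(OC)cc2)c(c1)C(O)c1cc(OC)cc2c1[C@@H](C(=O)OC)[C@H](c1ccc(OC)cc1)O2 | intermediate
16 | diaryl ketone: methyl (2R,3R)-4-[5-(tert-butoxycarbonyl)-2-(4-methoxybenzyloxy)benzoyl]-6-methoxy-2-(4-methoxyphenyl)-2,3-dihydrobenzofuran-3-carboxylate | CC(C)(C)OC(=O)c1ccc(OCc2ccc(OC)cc2)c(c1)C(=O)c1cc(OC)cc2c1[C@@H](C(=O)OC)[C@H](c1ccc(OC)cc1)O2 | intermediate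
17 | N-(tert-butyldimethylsilyl)hydrazone of 16 | CC(C)(C)OC(=O)c1ccc(OCc2ccc(OC)cc2)c(c1)C(=NN[Si](C)(C)C(C)(C)C)c1cc(OC)cc2c1[C@@H](C(=O)OC)[C@H](c1ccc(OC)cc1)O2 | intermediate
18 | hydrazone of 16 (C=N–NH2) | CC(C)(C)OC(=O)c1ccc(OCc2ccc(OC)cc2)c(c1)C(=NN)c1cc(OC)cc2c1[C@@H](C(=O)OC)[C@H](c1ccc(OC)cc1)O2 | intermediate
19 | diaryldiazomethane from 16 (C=N2 in place of C=O) | CC(C)(C)OC(=O)c1ccc(OCc2ccc(OC)cc2)c(c1)C(=[N+]=[N-])c1cc(OC)cc2c1[C@@H](C(=O)OC)[C@H](c1ccc(OC)cc1)O2 | intermediate
20 | tert-butyl (2S,3R)-3-[(2R,3R)-6-methoxy-3-(methoxycarbonyl)-2-(4-methoxyphenyl)-2,3-dihydrobenzofuran-4-yl]-2-(4-methoxyphenyl)-2,3-dihydrobenzofuran-5-carboxylate (DHB2 cis) | CC(C)(C)OC(=O)c1ccc2c(c1)[C@@H](c1cc(OC)cc3c1[C@@H](C(=O)OC)[C@H](c1ccc(OC)cc1)O3)[C@@H](c1ccc(OC)cc1)O2 | intermediate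
21 | (2R,3R)-3-[(2R,3R)-6-methoxy-3-(methoxycarbonyl)-2-(4-methoxyphenyl)-2,3-dihydrobenzofuran-4-yl]-2-(4-methoxyphenyl)-2,3-dihydrobenzofuran-5-carboxylic acid (DHB2 trans) | OC(=O)c1ccc2c(c1)[C@@H](c1cc(OC)cc3c1[C@@H](C(=O)OC)[C@H](c1ccc(OC)cc1)O3)[C@H](c1ccc(OC)cc1)O2 | intermediate
22 | methyl (2R,3R)-4-[(2R,3R)-5-(hydroxymethyl)-2-(4-methoxyphenyl)-2,3-dihydrobenzofuran-3-yl]-6-methoxy-2-(4-methoxyphenyl)-2,3-dihydrobenzofuran-3-carboxylate | OCc1ccc2c(c1)[C@@H](c1cc(OC)cc3c1[C@@H](C(=O)OC)[C@H](c1ccc(OC)cc1)O3)[C@H](c1ccc(OC)cc1)O2 | intermediate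
23 | aryl ether keto ester (phenol oxygen of 4 on the CH2 of 22) | COC(=O)C(=O)c1c(Br)cc(OC)cc1OCc1ccc2c(c1)[C@@H](c1cc(OC)cc3c1[C@@H](C(=O)OC)[C@H](c1ccc(OC)cc1)O3)[C@H](c1ccc(OC)cc1)O2 | intermediate
24 | N-tosylhydrazone of 23 | COC(=O)C(=NNS(=O)(=O)c1ccc(C)cc1)c1c(Br)cc(OC)cc1OCc1ccc2c(c1)[C@@H](c1cc(OC)cc3c1[C@@H](C(=O)OC)[C@H](c1ccc(OC)cc1)O3)[C@H](c1ccc(OC)cc1)O2 | intermediate
25 | aryl diazoacetate from 23 | COC(=O)C(=[N+]=[N-])c1c(Br)cc(OC)cc1OCc1ccc2c(c1)[C@@H](c1cc(OC)cc3c1[C@@H](C(=O)OC)[C@H](c1ccc(OC)cc1)O3)[C@H](c1ccc(OC)cc1)O2 | intermediate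
26 | bromo diester with DHB1 cis (DHB1 2R,3S; DHB2 and DHB3 2R,3R) | Brc1cc(OC)cc2c1[C@H](C(=O)OC)[C@H](c1ccc3c(c1)[C@@H](c1cc(OC)cc4c1[C@@H](C(=O)OC)[C@H](c1ccc(OC)cc1)O4)[C@H](c1ccc(OC)cc1)O3)O2 | intermediate
27 | bromo diester, all three rings 2R,3R (name as in step 17) | Brc1cc(OC)cc2c1[C@@H](C(=O)OC)[C@H](c1ccc3c(c1)[C@@H](c1cc(OC)cc4c1[C@@H](C(=O)OC)[C@H](c1ccc(OC)cc1)O4)[C@H](c1ccc(OC)cc1)O3)O2 | intermediate
28 | (E)-2-[2-(4-methoxyphenyl)ethenyl]-4,4,5,5-tetramethyl-1,3,2-dioxaborolane | COc1ccc(/C=C/B2OC(C)(C)C(C)(C)O2)cc1 | starting material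
29 | diester stilbene (27 with (E)-2-(4-methoxyphenyl)ethenyl in place of Br) | COc1ccc(/C=C/c2cc(OC)cc3c2[C@@H](C(=O)OC)[C@H](c2ccc4c(c2)[C@@H](c2cc(OC)cc5c2[C@@H](C(=O)OC)[C@H](c2ccc(OC)cc2)O5)[C@H](c2ccc(OC)cc2)O4)O3)cc1 | intermediate
30 | pentane-2,4-dione | CC(=O)CC(C)=O | starting material
31 | dilithium dianion of pentane-2,4-dione | [Li+].[Li+].[CH2-]C(=O)[CH-]C(C)=O | intermediate
32 | bis(triketone) (3,5-dioxohexanoyl group on C3 of DHB1 and of DHB3, all rings 2R,3R) | COc1ccc(/C=C/c2cc(OC)cc3c2[C@@H](C(=O)CC(=O)CC(C)=O)[C@H](c2ccc4c(c2)[C@@H](c2cc(OC)cc5c2[C@@H](C(=O)CC(=O)CC(C)=O)[C@H](c2ccc(OC)cc2)O5)[C@H](c2ccc(OC)cc2)O4)O3)cc1 | intermediate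
33 | bis aldol adduct (1-hydroxy-3,5-dioxocyclohexyl group on C3 of DHB1 and of DHB3) | COc1ccc(/C=C/c2cc(OC)cc3c2[C@@H](C2(O)CC(=O)CC(=O)C2)[C@H](c2ccc4c(c2)[C@@H](c2cc(OC)cc5c2[C@@H](C2(O)CC(=O)CC(=O)C2)[C@H](c2ccc(OC)cc2)O5)[C@H](c2ccc(OC)cc2)O4)O3)cc1 | intermediate
34 | tetraol pentamethyl ether (3,5-dihydroxyphenyl on C3 of DHB1 and of DHB3) | COc1ccc(/C=C/c2cc(OC)cc3c2[C@@H](c2cc(O)cc(O)c2)[C@H](c2ccc4c(c2)[C@@H](c2cc(OC)cc5c2[C@@H](c2cc(O)cc(O)c2)[C@H](c2ccc(OC)cc2)O5)[C@H](c2ccc(OC)cc2)O4)O3)cc1 | intermediate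
35 | CNP0184803.1 (all six stereocentres R, three 2,3-trans rings, E-alkene) | Oc1ccc(/C=C/c2cc(O)cc3c2[C@@H](c2cc(O)cc(O)c2)[C@H](c2ccc4c(c2)[C@@H](c2cc(O)cc5c2[C@@H](c2cc(O)cc(O)c2)[C@H](c2ccc(O)cc2)O5)[C@H](c2ccc(O)cc2)O4)O3)cc1 | target

**Step count**
Total: 21 steps. Longest linear sequence: 19 steps (steps 1–6 and 9–21 from compound 1); steps 7 and 8 form the ring B branch.

**Steps most likely to fail**

Step 19. Proton transfer from the acidic C3–H to the dianion may outrun acyl substitution at the hindered, α-branched esters, so that the esters are returned, or the chains may be cut again by retro-Claisen cleavage during the long reaction. The fallback changes the acyl donor to an aldehyde, which adds the dianion at −78 °C much faster than it is enolised. It sets out from 29, which is reduced with iBu2AlH (CH2Cl2, −78 → 0 °C) to the diol F1, and F1 is oxidised with Dess–Martin periodinane to the dialdehyde F2. Addition of the dianion 31 at −78 °C would give the bis(β-hydroxy diketone) F3 as a mixture of carbinol epimers, and oxidation of both carbinols (Dess–Martin periodinane or IBX) comes back to the route at 32.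

Step 20. Hydroxide may cleave the triketone chains by retro-Claisen fragmentation, or the hindered carbonyl on C3 may resist the aldol attack, so that the chains are lost before they aromatise. The fallback gives up ring synthesis at these two sites and attaches preformed arenes by nickel-catalysed decarboxylative arylation of redox-active esters. It sets out from 29, which is saponified (LiOH, THF/MeOH/H2O) to the diacid F4 and esterified with N-hydroxyphthalimide and diisopropylcarbodiimide to the bis(N-acyloxyphthalimide) F5. (3,5-Dimethoxyphenyl)zinc chloride F6 is made from 1 (n-BuLi, then ZnCl2) and coupled with F5 (NiCl2·glyme, 4,4'-di-tert-butyl-2,2'-bipyridine, THF/DMF, 25 °C). The C3 radical should be captured anti to the C2 aryl group, giving the nonamethyl ether F7 with both rings trans. BBr3 then comes back to the route at 35.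

Step 12. The N-unsubstituted hydrazone set free next to the methyl ester may acylate itself on that ester (seven-membered N-acyl hydrazone), or the oxidation may be slow and lead to azine formation, so that little diazo compound reaches the catalyst. The fallback reaches the same carbene without a free hydrazone and without oxidant. It sets out from 16, which is condensed with p-toluenesulfonyl hydrazide (MeOH/toluene, pyridinium p-toluenesulfonate cat., 60 °C) to the N-tosylhydrazone F8. Its sodium salt (NaH, THF) releases the diaryldiazomethane 19 slowly by Bamford–Stevens elimination under phase transfer (BnEt3NCl, toluene, 40 °C) in the presence of Rh2(R-PTAD)4, and the insertion comes back to the route at 20.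

**Further compounds**
F1 | step 19 | diol (both CO2CH3 groups of 29 reduced to CH2OH, configuration as in 29) | COc1ccc(/C=C/c2cc(OC)cc3c2[C@@H](CO)[C@H](c2ccc4c(c2)[C@@H](c2cc(OC)cc5c2[C@@H](CO)[C@H](c2ccc(OC)cc2)O5)[C@H](c2ccc(OC)cc2)O4)O3)cc1
F2 | step 19 | dialdehyde (CHO on C3 of DHB1 and of DHB3) | COc1ccc(/C=C/c2cc(OC)cc3c2[C@@H](C=O)[C@H](c2ccc4c(c2)[C@@H](c2cc(OC)cc5c2[C@@H](C=O)[C@H](c2ccc(OC)cc2)O5)[C@H](c2ccc(OC)cc2)O4)O3)cc1
F3 | step 19 | bis(1-hydroxy-3,5-dioxohexyl) compound (carbinol epimers) | COc1ccc(/C=C/c2cc(OC)cc3c2[C@@H](C(O)CC(=O)CC(C)=O)[C@H](c2ccc4c(c2)[C@@H](c2cc(OC)cc5c2[C@@H](C(O)CC(=O)CC(C)=O)[C@H](c2ccc(OC)cc2)O5)[C@H](c2ccc(OC)cc2)O4)O3)cc1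
F4 | step 20 | diacid (CO2H on C3 of DHB1 and of DHB3) | COc1ccc(/C=C/c2cc(OC)cc3c2[C@@H](C(=O)O)[C@H](c2ccc4c(c2)[C@@H](c2cc(OC)cc5c2[C@@H](C(=O)O)[C@H](c2ccc(OC)cc2)O5)[C@H](c2ccc(OC)cc2)O4)O3)cc1
F5 | step 20 | bis(N-acyloxyphthalimide) of F4 | COc1ccc(/C=C/c2cc(OC)cc3c2[C@@H](C(=O)ON2C(=O)c6ccccc6C2=O)[C@H](c2ccc4c(c2)[C@@H](c2cc(OC)cc5c2[C@@H](C(=O)ON2C(=O)c6ccccc6C2=O)[C@H](c2ccc(OC)cc2)O5)[C@H](c2ccc(OC)cc2)O4)O3)cc1
F6 | step 20 | (3,5-dimethoxyphenyl)zinc chloride | COc1cc([Zn]Cl)cc(OC)c1
F7 | step 20 | nonamethyl ether of the target (3,5-dimethoxyphenyl on C3 of DHB1 and of DHB3) | COc1ccc(/C=C/c2cc(OC)cc3c2[C@@H](c2cc(OC)cc(OC)c2)[C@H](c2ccc4c(c2)[C@@H](c2cc(OC)cc5c2[C@@H](c2cc(OC)cc(OC)c2)[C@H](c2ccc(OC)cc2)O5)[C@H](c2ccc(OC)cc2)O4)O3)cc1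
F8 | step 12 | N-tosylhydrazone of ketone 16 | CC(C)(C)OC(=O)c1ccc(OCc2ccc(OC)cc2)c(c1)C(=NNS(=O)(=O)c1ccc(C)cc1)c1cc(OC)cc2c1[C@@H](C(=O)OC)[C@H](c1ccc(OC)cc1)O2
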